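**Strategy.** Everything rests on cutting the dihydropyran ring fused to the C3–C4 enol ether of quinolone A: O–C4=C3–Ca–Cb–Cc (Ca, side-chain methine; Cb, fusion CH beside CMe2; Cc, fusion O–CH). Being the cyclic enol ether of a 1,3-dicarbonyl, this ring is the retron of an inverse-electron-demand oxa-Diels–Alder reaction. The precursor is three achiral pieces: 4-hydroxy-7,8-dimethoxy-1-methyl-2-quinolone, 3-hydroxy-3-methylbutanal and veprisine (the pyranoquinolone made from the same quinolone). A chiral-acid-catalysed Knoevenagel/[4+2] domino forms the heterodiene O=C4–C3=Ca in situ and adds it across the cis pyran alkene Cb=Cc of veprisine, creating two ring bonds, the final ring and all three stereocentres at once.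

Key step: step 5

Notation: in target 12 the pyran on quinolone A is numbered O1–C2–C3–C4, so Cc = C-2 (R), Cb = C-3 (S), Ca = C-4 (S); H-2/H-3 are cis and H-3/H-4 are trans.

Assumption: the sense of induction of the phosphoric acid in step 5 cannot be predicted with confidence; a first run shows the sense, and the TRIP enantiomer is chosen so that 12 is formed.

Step 1
Reactants: 1 1-bromo-2,3-dimethoxybenzene
Product: 2 2,3-dimethoxy-N-methylaniline
Conditions: MeNH2 (2 M in THF), BrettPhos Pd G3 (1 mol %), NaOtBu, THF, 25–50 °C
Reagents that add atoms: methylamine, CN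
Why: Buchwald–Hartwig amination; the BrettPhos ligand is known to stop at monoarylation of methylamine, and the C–Br bond is the only reactive site.

Step 2
Reactants: 2 2,3-dimethoxy-N-methylaniline; 3 bis(2,4,6-trichlorophenyl) malonate
Product: 5 4-hydroxy-7,8-dimethoxy-1-methylquinolin-2(1H)-one, via malonamic trichlorophenyl ester 4 (not isolated)
Conditions: Ph2O, 220 °C
Reagents that add atoms: none
Why: Cyclocondensation of an N-alkylaniline with an activated ("magic") malonate: N-acylation gives 4, which should close by thermal intramolecular C-acylation at the only free ortho position (para to the 3-OMe group) to the 4-hydroxy-2-quinolone.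

Step 3
Reactants: 5 4-hydroxy-7,8-dimethoxy-1-methylquinolin-2(1H)-one; 6 3-methylbut-2-enal
Product: 8 veprisine, via oxatriene 7 (not isolated)
Conditions: pyridine, MgSO4, 115 °C
Reagents that add atoms: none
Why: Knoevenagel condensation followed by oxa-6π-electrocyclisation of the 1-oxatriene; closure through the C4 oxygen should give the angular 2-quinolone, as is usual for N-methyl-4-hydroxy-2-quinolones.

Step 4
Reactants: 9 3-methylbutane-1,3-diol
Product: 10 3-hydroxy-3-methylbutanal
Conditions: TEMPO (10 mol %), PhI(OAc)2 (1.1 equiv), CH2Cl2, 0 → 25 °C; short silica plug, used at once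
Reagents that add atoms: none
Why: Oxoammonium (TEMPO/PhI(OAc)2) oxidation is selective for the primary alcohol and stops at the aldehyde, while the tertiary alcohol cannot be oxidised.

Step 5
Reactants: 5 4-hydroxy-7,8-dimethoxy-1-methylquinolin-2(1H)-one; 10 3-hydroxy-3-methylbutanal; 8 veprisine
Product: 12 (2R,3S,4S)-target, via ortho-quinone methide 11 (not isolated)
Conditions: TRIP (10 mol %, enantiomer giving the (2R,3S,4S)-target), 4 Å MS, CHCl3, 25 °C; 8 (2.5 equiv), 10 (1.5 equiv), slow addition of 5
Reagents that add atoms: none
Why: Proposed new method: the phosphoric acid catalyses Knoevenagel condensation of 5 with 10 to the 1-oxadiene 11 and then holds it by hydrogen bonds (P–OH to C4=O, P=O to the tertiary OH) while the electron-rich pyran alkene of 8 adds in an asynchronous inverse-electron-demand oxa-[4+2] cycloaddition, the C–C bond running ahead of the C–O bond. The closest known reaction types are the racemic amine-salt-catalysed domino Knoevenagel/hetero-Diels–Alder reaction of 4-hydroxy-2-quinolones or 4-hydroxycoumarins with aldehydes and alkenes, and chiral-phosphoric-acid-catalysed [4+2] cycloadditions of in-situ ortho-quinone methides with styrenes and enol ethers; their union on a quinolinedione heterodiene and a chromene-type dienophile is the untested part. The one ring closed, the dihydropyran O–C4=C3–Ca–Cb–Cc, is formed by an intermolecular [4+2] cycloaddition that is suprafacial on both partners (bonds Ca–Cb and O–Cc). Cb and Cc are fixed cis by the (Z)-alkene locked in the pyran ring of 8, Ca is set trans to the CMe2 arm on Cb by the exo approach of the bulky dienophile to the heterodiene with its side chain outside, and the absolute configuration of all three follows from the face of 11 left open by the 3,3′-aryl groups of the catalyst. Regiochemistry is secured by polarity (electrophilic Ca to the nucleophilic terminus Cb of the 1-alkoxydiene O–C=C–Cc=Cb of 8, oxygen to the cation-stabilising Cc), and the C4 ketone rather than the C2 lactam carbonyl acts as the heteroatom terminus because it is the more electrophilic carbonyl and the product keeps the 2-quinolone. Capture of 11 by 8 instead of by a second molecule of 5 is secured by excess 8 and slow addition of 5.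

**Compound list**

1 | 1-bromo-2,3-dimethoxybenzene | COc1cccc(Br)c1OC | starting material
2 | 2,3-dimethoxy-N-methylaniline | CNc1cccc(OC)c1OC | intermediate
3 | bis(2,4,6-trichlorophenyl) malonate | O=C(CC(=O)Oc1c(Cl)cc(Cl)cc1Cl)Oc1c(Cl)cc(Cl)cc1Cl | starting material
4 | 2,4,6-trichlorophenyl 3-[(2,3-dimethoxyphenyl)(methyl)amino]-3-oxopropanoate (not isolated) | COc1cccc(N(C)C(=O)CC(=O)Oc2c(Cl)cc(Cl)cc2Cl)c1OC | intermediate
5 | 4-hydroxy-7,8-dimethoxy-1-methylquinolin-2(1H)-one | COc1ccc2c(O)cc(=O)n(C)c2c1OC | intermediate
6 | 3-methylbut-2-enal | CC(C)=CC=O | starting material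
7 | 7,8-dimethoxy-1-methyl-3-(3-methylbut-2-en-1-ylidene)quinoline-2,4(1H,3H)-dione (oxatriene, not isolated) | COc1ccc2c(c1OC)N(C)C(=O)C(=CC=C(C)C)C2=O | intermediate
8 | veprisine, 7,8-dimethoxy-2,2,6-trimethyl-2,6-dihydro-5H-pyrano[3,2-c]quinolin-5-one | COc1ccc2c3OC(C)(C)C=Cc3c(=O)n(C)c2c1OC | intermediate
9 | 3-methylbutane-1,3-diol | CC(C)(O)CCO | starting material
10 | 3-hydroxy-3-methylbutanal | CC(C)(O)CC=O | intermediate
11 | 3-(3-hydroxy-3-methylbutylidene)-7,8-dimethoxy-1-methylquinoline-2,4(1H,3H)-dione (ortho-quinone methide, not isolated) | COc1ccc2c(c1OC)N(C)C(=O)C(=CCC(C)(C)O)C2=O | intermediate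
12 | target: cis-fused bis(dihydropyrano[3,2-c]quinolin-5-one); pyran A (O1–C2–C3–C4 on 7,8-dimethoxy-6-methylquinolone A) carries (4S)-4-(2-hydroxy-2-methylpropyl); C-3 (S) and C-2 (R) are also C-3′ and C-4′ of the 2′,2′-dimethyldihydropyran on the second 7,8-dimethoxy-6-methylquinolone; H-2/H-3 cis, H-3/H-4 trans | COc1ccc2c3c(c(=O)n(C)c2c1OC)[C@@H](CC(C)(C)O)[C@H]1[C@@H](O3)c2c(c3ccc(OC)c(OC)c3n(C)c2=O)OC1(C)C | target

**Totals.** Total step count: 5. Longest linear sequence: 4 steps (steps 1, 2, 3, 5); step 4 is a one-step side branch.

**Steps most likely to fail**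

Step 5. Face discrimination may be poor because the dienophile offers the catalyst no hydrogen-bond handle. The ortho-quinone methide may also be drained by Michael addition of a second quinolone or by isomerisation and dehydration towards veprisine, and the exo preference may erode. The fallback uses known chemistry and sets out from 5, 8 and 10. The three components are heated with ethylenediammonium diacetate (10 mol %) in toluene/MeCN at 80–100 °C, the established racemic domino Knoevenagel/hetero-Diels–Alder reaction. This should give the racemate, that is 12 together with the enantiomer of 12 F1. The two are separated by preparative HPLC on a polysaccharide chiral stationary phase, which returns the route at 12.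

Step 4. The β-hydroxy aldehyde may be lost by dehydration to the enal, by self-condensation or by evaporation during isolation. The fallback sets out from 9 and changes to a protecting-group approach. Silylation of both hydroxyls (TESOTf, 2,6-lutidine, CH2Cl2) should give the bis(triethylsilyl) ether F2. Swern oxidation, which cleaves and oxidises a primary triethylsilyl ether selectively, should give the silyloxy aldehyde F3, a robust and non-volatile partner. The domino reaction of step 5 is then run with F3 in place of 10. It should pass through the silylated ortho-quinone methide F4 to the silyl-protected adduct F5, and HF·pyridine in THF should free the tertiary alcohol, returning the route at 12.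

Step 3. Ring closure may compete through the lactam oxygen (linear pyrano[2,3-b] isomer), and the enal may self-condense in hot pyridine. The fallback sets out from 2. Thermal condensation with diethyl 2-(3-methylbut-2-en-1-yl)malonate (Ph2O, 250 °C) should give the 3-prenyl quinolone F6. Oxidative cyclisation with DDQ in refluxing benzene generates the same oxatriene 7 by dehydrogenation and, after electrocyclisation, returns the route at 8.

**Further compounds**

F1 | step 5 | enantiomer of 12 (second component of the racemate) | COc1ccc2c3c(c(=O)n(C)c2c1OC)[C@H](CC(C)(C)O)[C@@H]1[C@H](O3)c2c(c3ccc(OC)c(OC)c3n(C)c2=O)OC1(C)C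
F2 | step 4 | 3-methyl-1,3-bis(triethylsilyloxy)butane | CC[Si](CC)(CC)OCCC(C)(C)O[Si](CC)(CC)CC
F3 | step 4 | 3-methyl-3-(triethylsilyloxy)butanal | CC[Si](CC)(CC)OC(C)(C)CC=O
F4 | step 4 | 7,8-dimethoxy-1-methyl-3-[3-methyl-3-(triethylsilyloxy)butylidene]quinoline-2,4(1H,3H)-dione (not isolated) | COc1ccc2c(c1OC)N(C)C(=O)C(=CCC(C)(C)O[Si](CC)(CC)CC)C2=O
F5 | step 4 | triethylsilyl ether of 12 | COc1ccc2c3c(c(=O)n(C)c2c1OC)[C@@H](CC(C)(C)O[Si](CC)(CC)CC)[C@H]1[C@@H](O3)c2c(c3ccc(OC)c(OC)c3n(C)c2=O)OC1(C)C
F6 | step 3 | 4-hydroxy-7,8-dimethoxy-1-methyl-3-(3-methylbut-2-en-1-yl)quinolin-2(1H)-one | COc1ccc2c(O)c(CC=C(C)C)c(=O)n(C)c2c1OC
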